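## Retrosynthetic overview

1. Target 14 comes from α-face epoxidation of the C8=C9 alkene and C6-O-benzoylation of jaeschkeanadiol 12.
2. The seven-membered ring is closed last. C8=C9 forms by ring-closing metathesis of seco-diene 11, and C6–C7 forms by chelate-controlled methallylation of aldehyde 10.
3. Key step: the C1–C10 bond and the quaternary centre form in an anionic oxy-Cope [3,3] shift of dienol 8, with 1,3-chirality transfer from C6 to C1.
4. The five-membered ring is made first, by ozonolysis and aldol ring contraction of (S)-terpinen-4-ol 1. This compound supplies C4 (OH, iPr), and C4 relays every later stereocentre.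

Assumption: commercial (S)-(+)-terpinen-4-ol is used at ≥98% ee, and the product has the ee of that lot.

Daucane numbering is used throughout:
- C1 is the quaternary C–CH3.
- C4 is C(OH)iPr.
- C5 is the ring-fusion CH.
- C6 is the ester carbon.
- C8/C9 are the epoxide carbons.
- β is the face of the C1-methyl and C4-OH groups. α is the face of H-5 and iPr.

## Route

Step 1
Reactants: 1 (S)-(+)-terpinen-4-ol
Product: 3 (3S)-3-hydroxy-6-oxo-3-(propan-2-yl)heptanal, via secondary ozonide 2 (not isolated)
Conditions: O3, CH2Cl2, −78 °C; then Me2S, −78 °C → rt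
Reagents that add atoms: ozone [O-][O+]=O
Why: Ozonolysis (1,3-dipolar cycloaddition, cycloreversion, recombination) cleaves the only alkene and leaves the C4 carbinol centre untouched.

Step 2
Reactants: 3 (3S)-3-hydroxy-6-oxo-3-(propan-2-yl)heptanal
Product: 5 (5R)-5-hydroxy-2-methyl-5-(propan-2-yl)cyclopent-1-ene-1-carbaldehyde, via ketol 4 (not isolated)
Conditions: piperidine (cat.), AcOH (cat.), toluene, rt → 50 °C
Reagents that add atoms: none
Why: In this enamine-mediated intramolecular aldol condensation (5-enolexo), the aldehyde α-carbon C5 attacks the methyl ketone C1 and water is lost, while C4 has no α-H and keeps its configuration.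

Step 3
Reactants: 5 (5R)-5-hydroxy-2-methyl-5-(propan-2-yl)cyclopent-1-ene-1-carbaldehyde
Product: 6 1-[(5R)-5-hydroxy-2-methyl-5-(propan-2-yl)cyclopent-1-en-1-yl]but-3-en-1-ol (carbinol epimers, used together)
Conditions: allylMgBr (2.3 equiv), THF, −78 °C; aq. work-up
Reagents that add atoms: allylmagnesium bromide C=CC[Mg]Br
Why: Grignard 1,2-addition to the enal follows deprotonation of the tertiary OH, and the epimer ratio at the new carbinol does not matter because that centre is oxidised next.

Step 4
Reactants: 6 1-[(5R)-5-hydroxy-2-methyl-5-(propan-2-yl)cyclopent-1-en-1-yl]but-3-en-1-ol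
Product: 7 1-[(5R)-5-hydroxy-2-methyl-5-(propan-2-yl)cyclopent-1-en-1-yl]but-3-en-1-one
Conditions: Dess–Martin periodinane, NaHCO3, CH2Cl2, 0 °C
Reagents that add atoms: none
Why: Buffered Dess–Martin oxidation takes only the secondary alcohol and is mild enough not to move the β,γ-alkene into conjugation.

Step 5
Reactants: 7 1-[(5R)-5-hydroxy-2-methyl-5-(propan-2-yl)cyclopent-1-en-1-yl]but-3-en-1-one
Product: 8 (1S)-1-[(5R)-5-hydroxy-2-methyl-5-(propan-2-yl)cyclopent-1-en-1-yl]but-3-en-1-ol
Conditions: Zn(BH4)2, Et2O, −78 → −30 °C; aq. work-up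
Reagents that add atoms: none
Why: In this chelation-controlled 1,2-reduction, Zn ties C4–O and C6=O into a six-membered chelate whose α face carries the isopropyl group, so hydride enters from the β face and sets (1S).

Step 6
Reactants: 8 (1S)-1-[(5R)-5-hydroxy-2-methyl-5-(propan-2-yl)cyclopent-1-en-1-yl]but-3-en-1-ol
Product: 10 (1R,2R,5R)-2-hydroxy-5-methyl-2-(propan-2-yl)-5-(prop-2-en-1-yl)cyclopentane-1-carbaldehyde, via dipotassium enolate 9 (not isolated)
Conditions: KH (3 equiv), THF, 0 → 45 °C; AcOH, −78 °C; crude product with Et3N (cat.), CH2Cl2, rt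
Reagents that add atoms: none
Why: In this anionic oxy-Cope [3,3] rearrangement, A(1,3) strain with the ring methyl keeps the carbinol H in the alkene plane and K+ bridges the two alkoxides on the β side, so the C6–allyl bond stands on the α face and allyl moves suprafacially to C1 (methyl ends β), and C5 then equilibrates to the aldehyde trans to iPr and allyl.

Step 7
Reactants: 10 (1R,2R,5R)-2-hydroxy-5-methyl-2-(propan-2-yl)-5-(prop-2-en-1-yl)cyclopentane-1-carbaldehyde
Product: 11 (1R,2S,3R)-2-[(1S)-1-hydroxy-3-methylbut-3-en-1-yl]-3-methyl-1-(propan-2-yl)-3-(prop-2-en-1-yl)cyclopentan-1-ol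
Conditions: methallylMgCl (2.5 equiv), THF, −78 °C; aq. work-up
Reagents that add atoms: 2-methylallylmagnesium chloride CC(=C)C[Mg]Cl
Why: In this 1,3-chelation-controlled Grignard addition, the Mg alkoxide at C4 binds the aldehyde oxygen and the cis-vicinal C1-methyl blocks one carbonyl face, so attack from the open face gives (6S).

Step 8
Reactants: 11 (1R,2S,3R)-2-[(1S)-1-hydroxy-3-methylbut-3-en-1-yl]-3-methyl-1-(propan-2-yl)-3-(prop-2-en-1-yl)cyclopentan-1-ol
Product: 12 jaeschkeanadiol, (3R,3aS,4S,8aR)-6,8a-dimethyl-3-(propan-2-yl)-1,2,3,3a,4,5,8,8a-octahydroazulene-3,4-diol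
Conditions: Grubbs II (5 mol%), CH2Cl2 (5 mM), reflux
Reagents that add atoms: none
Why: Ring-closing metathesis of the allyl and methallyl arms gives the trisubstituted (Z) cycloheptene on the trans-disposed side chains, with free hydroxyls tolerated and no stereocentre touched.

Step 9
Reactants: 12 jaeschkeanadiol
Product: 13 jaeschkeanadiol 6-O-benzoate (teferidin)
Conditions: BzCl, DMAP (cat.), pyridine, rt → 40 °C
Reagents that add atoms: benzoyl chloride O=C(Cl)c1ccccc1
Why: DMAP-catalysed acylation reaches only the equatorial secondary C6-OH because the tertiary C4-OH is too hindered, and configuration is retained.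

Step 10
Reactants: 13 jaeschkeanadiol 6-O-benzoate
Product: 14 target, 8α,9α-epoxyjaeschkeanadiol 6-O-benzoate
Conditions: mCPBA, CH2Cl2, 0 °C
Reagents that add atoms: 3-chloroperoxybenzoic acid O=C(OO)c1cccc(Cl)c1
Why: In this Prilezhaev epoxidation the axial angular methyl shields the β face and the C6 ester is equatorial, so oxygen is delivered syn from the α face and sets (8R,9S).

## Compound list

1 | (S)-(+)-terpinen-4-ol | CC(C)[C@]1(O)CCC(C)=CC1 | starting material
2 | secondary ozonide of 1 | CC(C)[C@]1(O)CCC2(C)OOC(C1)O2 | intermediate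
3 | (3S)-3-hydroxy-6-oxo-3-(propan-2-yl)heptanal | CC(C)[C@](O)(CCC(C)=O)CC=O | intermediate
4 | ketol, 2,5-dihydroxy-2-methyl-5-(propan-2-yl)cyclopentane-1-carbaldehyde | CC(C)[C@]1(O)CCC(C)(O)C1C=O | intermediate
5 | (5R)-5-hydroxy-2-methyl-5-(propan-2-yl)cyclopent-1-ene-1-carbaldehyde | CC(C)[C@]1(O)CCC(C)=C1C=O | intermediate
6 | allyl carbinol, epimers at the carbinol carbon | CC(C)[C@]1(O)CCC(C)=C1C(O)CC=C | intermediate
7 | allyl ketone | CC(C)[C@]1(O)CCC(C)=C1C(=O)CC=C | intermediate
8 | (1S)-allyl carbinol | CC(C)[C@]1(O)CCC(C)=C1[C@@H](O)CC=C | intermediate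
9 | dipotassium alkoxide-enolate | CC(C)[C@]1([O-])CC[C@](C)(CC=C)C1=C[O-].[K+].[K+] | intermediate
10 | (1R,2R,5R)-2-hydroxy-5-methyl-2-(propan-2-yl)-5-(prop-2-en-1-yl)cyclopentane-1-carbaldehyde | CC(C)[C@]1(O)CC[C@](C)(CC=C)[C@H]1C=O | intermediate
11 | seco-diene diol | CC(C)[C@]1(O)CC[C@](C)(CC=C)[C@H]1[C@@H](O)CC(C)=C | intermediate
12 | jaeschkeanadiol | CC(C)[C@]1(O)CC[C@]2(C)CC=C(C)C[C@H](O)[C@H]21 | intermediate
13 | jaeschkeanadiol 6-O-benzoate | CC(C)[C@]1(O)CC[C@]2(C)CC=C(C)C[C@H](OC(=O)c3ccccc3)[C@H]21 | intermediate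
14 | 8α,9α-epoxyjaeschkeanadiol 6-O-benzoate | CC(C)[C@]1(O)CC[C@]2(C)C[C@@H]3O[C@]3(C)C[C@H](OC(=O)c3ccccc3)[C@H]21 | target

Total step count: 10. Longest linear sequence: 10.

## Steps most likely to fail

**Step 6.** Three things can go wrong.
- The dialkoxide may fragment by retro-allylation.
- The allyl group may leak to the wrong face.
- The β-hydroxy aldehyde may suffer retro-aldol cleavage while C5 is being equilibrated.

**Step 2.** The free tertiary aldol unit in 3 can revert by retro-aldol or dehydrate under amine/acid catalysis before the ring closes.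

The fallback sets out from 1 and returns at 5. It masks the hydroxyl first. TESOTf/2,6-lutidine gives the triethylsilyl ether F1. Ozonolysis through the ozonide F2, followed by Me2S, gives the silyloxy keto aldehyde F3. The same piperidinium acetate condensation runs through the silyloxy ketol F4 to the silyloxy enal F5. HF·pyridine then releases 5.

**Step 5.** The twisted, tetrasubstituted enone may not hold a clean zinc chelate, and the diastereomer ratio at C6 could then be low.

The fallback sets out from 7 and returns at 8. It makes the hydride delivery intramolecular. Chlorodiisopropylsilane with Et3N/DMAP puts a Si–H group on the C4 oxygen to give the hydridosilyl ether F6. SnCl4-promoted intramolecular hydrosilylation at −78 °C transfers hydride from the β side and closes the cyclic dioxasilinane F7. HF·pyridine cleaves F7 to 8.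

## Further compounds

F1 | step 2 | triethylsilyl ether of 1 | CC(C)[C@]1(O[Si](CC)(CC)CC)CCC(C)=CC1
F2 | step 2 | ozonide of F1 | CC(C)[C@]1(O[Si](CC)(CC)CC)CCC2(C)OOC(C1)O2
F3 | step 2 | (3S)-6-oxo-3-(propan-2-yl)-3-(triethylsilyloxy)heptanal | CC(C)[C@](O[Si](CC)(CC)CC)(CCC(C)=O)CC=O
F4 | step 2 | silyloxy ketol | CC(C)[C@]1(O[Si](CC)(CC)CC)CCC(C)(O)C1C=O
F5 | step 2 | triethylsilyl ether of 5 | CC(C)[C@]1(O[Si](CC)(CC)CC)CCC(C)=C1C=O
F6 | step 5 | diisopropylhydridosilyl ether of 7 | CC(C)[C@]1(O[SiH](C(C)C)C(C)C)CCC(C)=C1C(=O)CC=C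
F7 | step 5 | cyclic diisopropylsilylene derivative of 8 | CC(C)[C@]12CCC(C)=C1[C@H](CC=C)O[Si](C(C)C)(C(C)C)O2
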